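**Retrosynthetic overview**
- The ArCH2–Ar bond is cut last: the target becomes two molecules of aspidinol plus formaldehyde. In the forward direction one aspidinol is turned in situ into its ortho-quinone methide and the second adds to it in an intermolecular Michael addition.
- Aspidinol comes from its bis-MOM ether, made by oxidising the carbinol from butanal and the aryllithium obtained by directed ortho-lithiation of 1-methoxy-2-methyl-3,5-bis(methoxymethoxy)benzene between its two OMOM groups.
- That arene comes from 2,4,6-trihydroxybenzaldehyde: MOM on the two non-chelated OH groups, methyl on the chelated OH, then CHO → CH3, which fixes the Me/OMe/OH pattern without regiochemical ambiguity.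
- No ring is formed: both benzene rings come intact from the starting aldehyde.

Assumption: the target SMILES has no stereocentre and no stereogenic double bond, so the compound is achiral and "single enantiomer" means this one compound.

**Step 1**
Reactants: 1 2,4,6-trihydroxybenzaldehyde
Product: 2 2-hydroxy-4,6-bis(methoxymethoxy)benzaldehyde
Conditions: MOMCl (2.1 equiv), i-Pr2NEt (2.5 equiv), CH2Cl2, 0 °C → rt
Reagents that add atoms: chloromethyl methyl ether (MOMCl), COCCl
Why: Williamson-type O-alkylation takes the two non-chelated phenols, while the third, hydrogen-bonded to the formyl oxygen, is the least nucleophilic and stays free, which differentiates the three oxygens.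

**Step 2**
Reactants: 2 2-hydroxy-4,6-bis(methoxymethoxy)benzaldehyde
Product: 3 2-methoxy-4,6-bis(methoxymethoxy)benzaldehyde
Conditions: MeI (2 equiv), K2CO3 (2 equiv), DMF, 40 °C
Reagents that add atoms: iodomethane (MeI), CI
Why: Williamson ether synthesis on the only free phenol (its chelate is broken by carbonate in warm DMF) places the future methoxy group next to the formyl carbon.

**Step 3**
Reactants: 3 2-methoxy-4,6-bis(methoxymethoxy)benzaldehyde
Product: 5 1-methoxy-2-methyl-3,5-bis(methoxymethoxy)benzene, via aldehyde hydrazone 4 (not isolated)
Conditions: N2H4·H2O (6 equiv), KOH (4 equiv), diethylene glycol, 130 °C, then 195 °C with distillation of H2O and excess N2H4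
Reagents that add atoms: none
Why: Wolff–Kishner reduction (Huang-Minlon procedure) converts the formyl group into the C-methyl group through the hydrazone, and MOM acetals and aryl methyl ethers are inert to hot alkali.

**Step 4**
Reactants: 5 1-methoxy-2-methyl-3,5-bis(methoxymethoxy)benzene; 6 butanal
Product: 8 racemic 1-[4-methoxy-2,6-bis(methoxymethoxy)-3-methylphenyl]butan-1-ol, via aryllithium 7 (not isolated)
Conditions: n-BuLi (1.2 equiv), THF, 0 °C, 1 h; then 6 (1.5 equiv), −78 °C → 0 °C; H2O quench
Reagents that add atoms: none
Why: Directed ortho-metalation occurs at the ring CH flanked by two OMOM groups (stronger, chelating directors than OMe) and the aryllithium adds 1,2 to butanal; the carbinol stereocentre forms racemic and is erased in step 5.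

**Step 5**
Reactants: 8 racemic 1-[4-methoxy-2,6-bis(methoxymethoxy)-3-methylphenyl]butan-1-ol
Product: 9 1-[4-methoxy-2,6-bis(methoxymethoxy)-3-methylphenyl]butan-1-one
Conditions: Dess–Martin periodinane (DMP, 1.3 equiv), CH2Cl2, 0 °C → rt
Reagents that add atoms: none
Why: Dess–Martin oxidation of the hindered benzylic secondary alcohol gives the aryl ketone under conditions that leave MOM and methyl ethers untouched and removes the only stereocentre.

**Step 6**
Reactants: 9 1-[4-methoxy-2,6-bis(methoxymethoxy)-3-methylphenyl]butan-1-one
Product: 10 aspidinol = 1-(2,6-dihydroxy-4-methoxy-3-methylphenyl)butan-1-one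
Conditions: 3 M HCl in MeOH, 50 °C
Reagents that add atoms: none
Why: Acid-catalysed acetal solvolysis removes both MOM groups (methanol traps the CH2 unit as dimethoxymethane) while the aryl methyl ether and the ketone are stable.

**Step 7**
Reactants: 10 aspidinol (2 equiv); 11 formaldehyde
Product: 14 methylenebis(aspidinol) = 1,1'-[methylenebis(2,6-dihydroxy-4-methoxy-5-methyl-3,1-phenylene)]bis(butan-1-one), via 5-(hydroxymethyl)aspidinol 12 (not isolated), via ortho-quinone methide 13 (not isolated)
Conditions: 11 (37% aq., 0.5 equiv per 10), degassed 1% aq. NaOH (1.1 equiv per 10), N2, 0 °C → rt, 1 h; then 1 M HCl to pH 2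
Reagents that add atoms: none
Why: The phenolate of 10 is hydroxymethylated at its only free ring carbon (aldol-type Lederer–Manasse addition), 12 loses hydroxide to give 13, and a second phenolate of 10 adds to 13 in an intermolecular Michael addition that forms the ArCH2–Ar bond and rearomatises, with no stereocentre created.

**Compound list**
1 | 2,4,6-trihydroxybenzaldehyde | O=Cc1c(O)cc(O)cc1O | starting material
2 | 2-hydroxy-4,6-bis(methoxymethoxy)benzaldehyde | O=Cc1c(O)cc(OCOC)cc1OCOC | intermediate
3 | 2-methoxy-4,6-bis(methoxymethoxy)benzaldehyde | O=Cc1c(OC)cc(OCOC)cc1OCOC | intermediate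
4 | (E)-[2-methoxy-4,6-bis(methoxymethoxy)benzylidene]hydrazine (aldehyde hydrazone, formed in situ) | N/N=C/c1c(OC)cc(OCOC)cc1OCOC | intermediate
5 | 1-methoxy-2-methyl-3,5-bis(methoxymethoxy)benzene | Cc1c(OC)cc(OCOC)cc1OCOC | intermediate
6 | butanal | CCCC=O | starting material
7 | [4-methoxy-2,6-bis(methoxymethoxy)-3-methylphenyl]lithium (formed in situ) | [Li]c1c(OCOC)c(C)c(OC)cc1OCOC | intermediate
8 | racemic 1-[4-methoxy-2,6-bis(methoxymethoxy)-3-methylphenyl]butan-1-ol | CCCC(O)c1c(OCOC)c(C)c(OC)cc1OCOC | intermediate
9 | 1-[4-methoxy-2,6-bis(methoxymethoxy)-3-methylphenyl]butan-1-one | CCCC(=O)c1c(OCOC)c(C)c(OC)cc1OCOC | intermediate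
10 | aspidinol, 1-(2,6-dihydroxy-4-methoxy-3-methylphenyl)butan-1-one | CCCC(=O)c1c(O)c(C)c(OC)cc1O | intermediate
11 | formaldehyde | C=O | starting material
12 | 1-[2,6-dihydroxy-3-(hydroxymethyl)-4-methoxy-5-methylphenyl]butan-1-one (formed in situ) | CCCC(=O)c1c(O)c(C)c(OC)c(CO)c1O | intermediate
13 | 2-butanoyl-3-hydroxy-5-methoxy-4-methyl-6-methylidenecyclohexa-2,4-dien-1-one (ortho-quinone methide, formed in situ) | C=C1C(=O)C(C(=O)CCC)=C(O)C(C)=C1OC | intermediate
14 | methylenebis(aspidinol), 1,1'-[methylenebis(2,6-dihydroxy-4-methoxy-5-methyl-3,1-phenylene)]bis(butan-1-one) | CCCC(=O)c1c(O)c(C)c(OC)c(Cc2c(O)c(C(=O)CCC)c(O)c(C)c2OC)c1O | target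

**Totals**
Total step count: 7. Longest linear sequence: 7 steps (1 → 14); butanal 6 enters at step 4 and two molecules of 10 are joined with 11 at step 7.

**Steps most likely to fail, with fallbacks**

Step 7 (bridging). The risks are air oxidation of the electron-rich phenolate, stalling at 12 if the formaldehyde dose is off, and attack of 13 at oxygen or at the methyl-bearing ring carbon. The fallback sets out from 10 and returns at 14. One portion of 10 is treated with piperidine and aqueous formaldehyde in EtOH at rt (phenolic Mannich reaction) to give the isolable Mannich base 1-[2,6-dihydroxy-4-methoxy-3-methyl-5-(piperidin-1-ylmethyl)phenyl]butan-1-one F3. Heating F3 with one further equivalent of 10 in toluene at 100 °C expels piperidine to give the quinone methide 13 in the absence of free formaldehyde and strong base, and 10 adds to it in the same Michael sense to give 14.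

Step 4 (lithiation and addition). The risks are partial lithiation at the CH between OMOM and OMe, and enolisation of butanal by the hindered aryllithium. The fallback sets out from 5 and returns at 10, bypassing 8 and 9. Both MOM groups of 5 are removed with HCl in MeOH at 40 °C to give 5-methoxy-4-methylbenzene-1,3-diol F2. F2 is C-acylated with butanoic acid in BF3·OEt2 at 80 °C (Friedel–Crafts acylation). The isomer acylated between the two hydroxyls is 10; it is separated by chromatography or crystallisation from the isomer acylated between OH and OMe.

Step 3 (Wolff–Kishner at 195 °C). The risks are azine formation and partial ether cleavage in hot alkali. The fallback sets out from 3 and returns at 5. NaBH4 in MeOH at 0 °C reduces 3 to the benzylic alcohol [2-methoxy-4,6-bis(methoxymethoxy)phenyl]methanol F1. Its very electron-rich benzylic C–O bond is then hydrogenolysed with H2 (1 atm) over 10% Pd/C in EtOAc containing 1% AcOH at rt to give 5.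

**Further compounds**
F1 | step 3 | [2-methoxy-4,6-bis(methoxymethoxy)phenyl]methanol | OCc1c(OC)cc(OCOC)cc1OCOC
F2 | step 4 | 5-methoxy-4-methylbenzene-1,3-diol | COc1cc(O)cc(O)c1C
F3 | step 7 | 1-[2,6-dihydroxy-4-methoxy-3-methyl-5-(piperidin-1-ylmethyl)phenyl]butan-1-one | CCCC(=O)c1c(O)c(C)c(OC)c(CN2CCCCC2)c1O
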